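Late in the west flask, which is the flask asked about, nothing moves. From 1.00 min to 12.0 min its target reads a mean of 44.8 %, and the south flask reads 31.5 % from 10.0 s on.

common to all: starting material 0.0050 M; free catalyst 10 µM; impurity 14 µM

| charge | partner | second substrate | remark | time |
|---|---|---|---|---|
| west | 4.5 mM | 1 mM | the very flask that is asked about, followed so far |  |
| south | 3 mM | 1 mM | run made earlier |  |
| flask | 4.50 mM | 1.00 mM |  | 12 min |

west run (percent of the starting material charged): time / min: target / % = 1.00: 44; 1.50: 43; 2.50: 47; 4.00: 45; 8.00: 45; 12.0: 45

south run (percent of the starting material charged): time / s: target / % = 10.0: 32; 12.0: 28; 20.0: 32; 30.0: 30; 50.0: 33; 60.0: 34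

(scatter of a reading: 1.5 percentage points)

- target taken out counts as made
- the earlier runs were read with a standard deviation of 1.5 percentage points
- on the list of suspects stand: starting material + partner + free catalyst -> free catalyst + target; second substrate + partner + free catalyst -> free catalyst + second product; free catalyst + impurity -> spent catalyst
- additions bring no volume worth counting

- elm: at 12 min add partner, 50.0 % of the amount charged, then wait 6.0 min
- cedar: at 12 min add free catalyst, 100 % of the amount charged, then wait 6.0 min
- alder: change nothing and wait 6.0 min more
- birch: at 12 min take out 90 % of the target then present, then wait 6.0 min

* target, in percent of the starting material first charged, at 12 min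
* the remedy with the largest gain of target, or "none" below 2 percentage points (elm / cedar / alder / birch / none)
* target present, with what was taken out counted in, in percent of the starting material first charged, after elm
* target present, with what was taken out counted in, in percent of the starting material first charged, after alder

Has partner run out? No. In the west flask, target and the whole second substrate together take 3.24 mM of 4.5 mM.

So we suspect the catalyst. Impurity exceeds free catalyst, 14 µM against 10 µM, so the poisoning step can take up the free catalyst, and 4.00 µM of impurity outlasts it.

Each catalyst lost takes one impurity with it. We can therefore join the two ends without knowing the time course. We define the dose D as the poisoning rate constant times the time integral of free catalyst, and it equals the logarithm of charged impurity over impurity left: 1.25. Partner does not enter D, and west and south have the same catalyst and impurity charges, so they share it.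

But does that fit two different yields? Let y be the target fraction and B the mean partner, taken as the charge less half of what target used. Then s = ln(1/(1-y))/(D·B) should match between flasks. West gives 0.141 mM⁻¹ and south gives 0.136 mM⁻¹.

The objection is that second substrate also uses partner. Taking half its charge off both means gives 0.165 mM⁻¹ and 0.176 mM⁻¹. The readings shift s but still match roughly.

So we commit to 44.8 % now, and the same after elm and alder, since neither brings catalyst. Birch brings none either, and the list holds no step back from target. Cedar brings 10 µM against 4.00 µM of impurity left, so D has no finite value there. Target and second substrate then share the partner left, so we name cedar as best and give no figure for its gain.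

The forecast says 45 % (44 % to 46 %), 45 % after elm, 45 % after alder, and cedar as best, on the ground that “Each run therefore gets a fixed catalyst exposure”.

The simulation gives 44.0 % at 12 min, 44.0 % after elm and 44.0 % after alder. The best remedy is cedar, with a gain of 36 percentage points.

    starting material + partner + free catalyst → free catalyst + target (k = 9.90 × 10⁶ M⁻² s⁻¹)
    second substrate + partner + free catalyst → free catalyst + second product (k = 4.10 × 10⁶ M⁻² s⁻¹)
    free catalyst + impurity → spent catalyst (k = 65000 M⁻¹ s⁻¹)

In the west flask impurity stands at 29 % of its charge, which is a dose of 1.25. The neighbouring flask differs from it in impurity alone, with 5.6 × 10⁻⁵ M. Its dose is 0.197, smaller than the west flask's. We take s as read on west, and a mean partner of 4.18 mM from the 86 % that the neighbouring flask keeps. That reckons 11.0 % of target. The neighbouring flask gives 11.7 % at 12.0 min, with 88 % of its starting material left.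

The runs stem from a simulated flask with constants of no real substance, noise included.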